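Amounts first: before any rate, I ask how much reagent each flask holds against what its substrate can take up.

| setting | noon | winter | Saturday's | Friday's |
|---|---|---|---|---|
| substrate | 0.010 M | 0.039 M | 0.050 M | 0.015 M |
| reagent | 0.125 M | 0.125 M | 0.125 M | 0.125 M |
| scavenger | 0.050 M (fed, over 4.0 d) | 0.050 M (fed, over 4.0 d) | 0.0500 M (fed, over 4.0 d) | 0.0500 M (fed, over 4.0 d) |
| temperature | 0 °C | 25 °C |  |  |
| remark | run made earlier; the fed solution adds 0.50 times the starting volume | run made earlier; the fed solution adds 0.50 times the starting volume | at 5 °C until 50 h, from then on at 45 °C; the fed solution adds 0.50 times the starting volume | at 5 °C throughout; the fed solution adds 0.50 times the starting volume |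
| time |  |  | 4.0 d | 4.0 d |

noon run (percent of the substrate charged)

| time / d | tris adduct / % | substrate / % |
|---|---|---|
| 0.250 | 5 | 46 |
| 0.625 | 19 | 14 |
| 1.25 | 54 | 6 |
| 2.08 | 79 | 0 |
| 3.00 | 93 | 0 |

winter run (percent of the substrate charged)

| time / h | tris adduct / % | substrate / % |
|---|---|---|
| 6.00 | 59 | 2 |
| 10.0 | 71 | 0 |
| 15.0 | 81 | 1 |
| 20.0 | 86 | 0 |
| 25.0 | 86 | 2 |

(each reading ± 1.5 percentage points)

- amounts are per litre of the starting volume; all of the dose is in the solution fed

1. which of the two ends with the higher amount of tris adduct, in percent of the substrate charged ("neither" if they lie within 2 percentage points) (Saturday's / Friday's / neither)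
2. tris adduct at the end, in percent of the substrate charged, Saturday's
3. tris adduct at the end, in percent of the substrate charged, Friday's

A tris adduct holds 3 reagent units, as its name says, so tris adduct cannot exceed the reagent charged divided by 3. Saturday's has 83.3% as its coverage c, the reagent charged over 3 times the substrate charged. Where the reagent charged exceeds 3 times the substrate charged, c sets no cap.

  c, Saturday's = 0.125 M / (3 × 0.050 M) = 83.3%
  c, Friday's = 0.125 M / (3 × 0.015 M) = 278%

So reagent is the limiting reagent in Saturday's, where 0.125 M stands below the 0.150 M that full conversion takes.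

Now the question turned round. For Saturday's to end on top, Friday's has to stop below that cap. But the noon run, with the same 0.125 M of reagent and with less substrate than Friday's, 0.010 M against 0.015 M, is colder than Friday's and already reads 93% at 3.00 d, which is more than the cap.

The cap is a bound, not an estimate: the winter run has c = 107% and reads 86% at 25.0 h. I commit to Friday's ahead, with Saturday's somewhere under 83.3%.

The forecast says Friday's, with 41% for Saturday's and 96% for Friday's. Its figure for Saturday's is its own reckoning and lies lower than my cap. Its ground: “Substrate plus scavenger exhaust the reagent near 1.9 d, before the heating at 50 h, so warming does nothing.”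

The flask gives Friday's: 55.8% in Saturday's, under its c of 83.3%, and 99.5% in Friday's.

    reagent + bis adduct → tris adduct + released group (k = 0.952 M⁻¹ h⁻¹, Ea = 58.0 kJ mol⁻¹)
    scavenger + released group → scavenged by-product (k = 119 M⁻¹ h⁻¹, Ea = 42.0 kJ mol⁻¹)
    reagent + released group ⇌ idle adduct, settled at all times (K = 10.3 M⁻¹, ΔH = −37.0 kJ mol⁻¹)
    substrate + reagent → first product + released group (k = 2.08 M⁻¹ h⁻¹, Ea = 72.0 kJ mol⁻¹)
    reagent + first product → bis adduct + released group (k = 2.68 M⁻¹ h⁻¹, Ea = 72.0 kJ mol⁻¹)
    released group → by-product carried off (k = 0.239 h⁻¹, Ea = 80.0 kJ mol⁻¹)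
    (constants at 5 °C)

Saturday's reached its change of temperature at 2.08 d with tris adduct at 45.5%, bis adduct at 41.5% and reagent still at 8.67% of its charge; at 45 °C the steps taking reagent ran on that remainder, and at 4.00 d reagent stood at 0% and tris adduct at 55.8%. Friday's stayed at 5 °C with reagent at 64.1% of its charge at the end, while bis adduct fell from 7.34% at 2.00 d to 0.522%. That remainder in Saturday's is where forecast and flask part.

A neighbour of Friday's with 0.031 M of reagent has c = 68.9%, so its tris adduct must stay under that. It ends at 22.5%, with 44.1% bis adduct and 20.2% first product.

(The numbers in the tables were computed for an exercise, and the scatter is random.)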